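**Retrosynthetic overview**
1. Ester C–O bond last: target ⇒ (S)-benzylic alcohol with free chelated phenol + (Z)-4-acetoxy-2-methylbut-2-enoic acid, joined by mixed-anhydride acylation (retention at carbon).
2. (S)-Carbinol ⇐ Ru–TsDPEN transfer hydrogenation of the acetyl group of 1-(5-acetyl-2-hydroxyphenyl)-3-methylbut-2-en-1-one. The phenol stays a methyl ether until the enone is in place, then BCl3 frees it.
3. Key C–C bond: ArC(=O)–CH2, from the aryl aldehyde used as an acyl anion (NHC, Breslow intermediate) and a π-methallyl-Pd electrophile, two natively electrophilic carbons. The C=C then moves into conjugation. The aldehyde comes from Rieche formylation of 4-methoxyacetophenone.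
4. Acid ⇐ Z-selective Ando HWE of a tert-butyl diphenylphosphonopropionate with acetoxyacetaldehyde, then TFA.
5. No ring is formed: the benzene ring is bought with the acetyl and oxygen substituents in place.

Assumption: anions, metal complexes and catalyst-bound species (Breslow intermediate, π-allyl-Pd, phosphonate anion) are treated as mechanism and carry no number.

**Route**

Step 1
Reactants: 1 4-methoxyacetophenone
Product: 3 5-acetyl-2-methoxybenzaldehyde, via α-chloro ether 2 (not isolated)
Conditions: Cl2CHOMe (1.5 equiv), TiCl4 (2.5 equiv), CH2Cl2, 0 °C → rt; then ice/H2O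
Reagents that add atoms: dichloromethyl methyl ether COC(Cl)Cl; water O
Why: Rieche formylation (Friedel–Crafts-type SEAr); the methoxy group (ortho-directing, para blocked) and the acetyl group (meta-directing) point to the same carbon, so one regioisomer forms and the α-chloro ether is hydrolysed on work-up.

Step 2
Reactants: 3 5-acetyl-2-methoxybenzaldehyde; 4 2-methylallyl acetate
Product: 6 1-(5-acetyl-2-methoxyphenyl)-3-methylbut-2-en-1-one, via β,γ-enone 5 (not isolated)
Conditions: 3-(2,6-diisopropylphenyl)-5,6,7,8-tetrahydro-4H-cyclohepta[d]thiazol-3-ium perchlorate (10 mol %), [Pd(allyl)Cl]2 (2.5 mol %), dppf (6 mol %), K2CO3 (1.2 equiv), THF, 60 °C; then DBU (0.2 equiv), rt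
Reagents that add atoms: none
Why: Proposed new method: the thiazolylidene adds only to the aldehyde (the aryl methyl ketone forms no Breslow intermediate), and the resulting Breslow enaminol, an acyl anion equivalent, attacks the π-(2-methylallyl)palladium cation formed from 4 by Tsuji–Trost ionization, so the formyl carbon and the allylic carbon, both natively electrophilic, are joined; K2CO3 takes up the acetic acid and regenerates the carbene, and DBU then moves the 1,1-disubstituted C=C into conjugation (no chromanone can form while the phenol is a methyl ether); closest known reaction type: synergistic NHC/Pd allylation of aryl aldehyde acyl anions with allylic carbonates.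

Step 3
Reactants: 6 1-(5-acetyl-2-methoxyphenyl)-3-methylbut-2-en-1-one
Product: 8 1-(5-acetyl-2-hydroxyphenyl)-3-methylbut-2-en-1-one, via boron chelate 7 (not isolated)
Conditions: BCl3 (2.2 equiv), CH2Cl2, −78 → 0 °C; then cold aq. NaHCO3
Reagents that add atoms: none
Why: Chelation-assisted Lewis-acid demethylation of an ortho-acyl aryl methyl ether (chloride SN2 at CH3); the six-membered O–B–O chelate holds the phenol oxygen away from the enone β-carbon, so oxa-Michael closure to the chromanone is blocked until cold hydrolysis.

Step 4
Reactants: 8 1-(5-acetyl-2-hydroxyphenyl)-3-methylbut-2-en-1-one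
Product: 9 1-{2-hydroxy-5-[(1S)-1-hydroxyethyl]phenyl}-3-methylbut-2-en-1-one
Conditions: RuCl[(S,S)-TsDPEN](p-cymene) (1 mol %), HCO2H/Et3N (5:2), EtOAc, 30 °C
Reagents that add atoms: none
Why: Noyori–Ikariya asymmetric transfer hydrogenation; the (S,S)-catalyst delivers hydride to the Re face of the aryl methyl ketone and sets the (S)-carbinol as it does for acetophenone, while the H-bonded, cross-conjugated enone carbonyl with its fully substituted β-carbon reacts much more slowly.

Step 5
Reactants: 10 tert-butyl 2-bromopropanoate; 11 diphenyl phosphite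
Product: 12 tert-butyl 2-(diphenoxyphosphoryl)propanoate
Conditions: Et3N (1.1 equiv), CH2Cl2, 0 °C → rt
Reagents that add atoms: none
Why: Michaelis–Becker-type P-alkylation; the phosphite anion displaces the activated α-bromide, and the racemic stereocentre does not matter because it becomes sp2 in step 6.

Step 6
Reactants: 12 tert-butyl 2-(diphenoxyphosphoryl)propanoate; 13 2-oxoethyl acetate (acetoxyacetaldehyde)
Product: 14 tert-butyl (2Z)-4-acetoxy-2-methylbut-2-enoate
Conditions: NaH (1.05 equiv), THF, 0 °C; then 13, −78 → 0 °C; chromatography to remove the minor E isomer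
Reagents that add atoms: none
Why: Ando-type Z-selective Horner–Wadsworth–Emmons olefination; the electron-poor diaryl phosphonate makes the kinetic adduct collapse before it equilibrates, which places CH2OAc cis to the ester.

Step 7
Reactants: 14 tert-butyl (2Z)-4-acetoxy-2-methylbut-2-enoate
Product: 15 (2Z)-4-acetoxy-2-methylbut-2-enoic acid
Conditions: TFA/CH2Cl2 (1:4), 0 °C → rt
Reagents that add atoms: none
Why: Acidolysis of the tert-butyl ester (E1 loss of isobutene) leaves the primary acetate and the Z-alkene untouched; because the γ-oxygen is acetylated, the Z-acid cannot lactonize to the butenolide.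

Step 8
Reactants: 15 (2Z)-4-acetoxy-2-methylbut-2-enoic acid; 9 1-{2-hydroxy-5-[(1S)-1-hydroxyethyl]phenyl}-3-methylbut-2-en-1-one
Product: 17 (1S)-1-[4-hydroxy-3-(3-methylbut-2-enoyl)phenyl]ethyl (2Z)-4-acetoxy-2-methylbut-2-enoate, via mixed anhydride 16 (not isolated)
Conditions: 2,4,6-Cl3C6H2COCl (1.05 equiv), Et3N (2.2 equiv), toluene, rt, 1 h; then 9 (0.95 equiv), DMAP (5 mol %), 0 °C → rt
Reagents that add atoms: none
Why: Yamaguchi mixed-anhydride esterification; the secondary alcohol attacks the unhindered enoyl carbonyl with retention at the carbinol carbon (its C–O bond is not broken), the chelated phenol is much less nucleophilic, and low DMAP loading and temperature limit Z→E isomerization.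

**Compound list**
1 | 4-methoxyacetophenone | COc1ccc(C(C)=O)cc1 | starting material
2 | 1-{3-[chloro(methoxy)methyl]-4-methoxyphenyl}ethan-1-one (α-chloro ether, racemic) | COc1ccc(C(C)=O)cc1C(Cl)OC | intermediate
3 | 5-acetyl-2-methoxybenzaldehyde | COc1ccc(C(C)=O)cc1C=O | intermediate
4 | 2-methylallyl acetate | CC(=C)COC(C)=O | starting material
5 | 1-(5-acetyl-2-methoxyphenyl)-3-methylbut-3-en-1-one (β,γ-enone) | COc1ccc(C(C)=O)cc1C(=O)CC(C)=C | intermediate
6 | 1-(5-acetyl-2-methoxyphenyl)-3-methylbut-2-en-1-one | COc1ccc(C(C)=O)cc1C(=O)C=C(C)C | intermediate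
7 | [4-acetyl-2-(3-methylbut-2-enoyl)phenoxy]dichloroborane (boron chelate) | CC(=O)c1ccc(OB(Cl)Cl)c(C(=O)C=C(C)C)c1 | intermediate
8 | 1-(5-acetyl-2-hydroxyphenyl)-3-methylbut-2-en-1-one | CC(=O)c1ccc(O)c(C(=O)C=C(C)C)c1 | intermediate
9 | 1-{2-hydroxy-5-[(1S)-1-hydroxyethyl]phenyl}-3-methylbut-2-en-1-one | C[C@H](O)c1ccc(O)c(C(=O)C=C(C)C)c1 | intermediate
10 | tert-butyl 2-bromopropanoate (racemic) | CC(Br)C(=O)OC(C)(C)C | starting material
11 | diphenyl phosphite | O=[PH](Oc1ccccc1)Oc1ccccc1 | starting material
12 | tert-butyl 2-(diphenoxyphosphoryl)propanoate (racemic) | CC(C(=O)OC(C)(C)C)P(=O)(Oc1ccccc1)Oc1ccccc1 | intermediate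
13 | 2-oxoethyl acetate (acetoxyacetaldehyde) | CC(=O)OCC=O | starting material
14 | tert-butyl (2Z)-4-acetoxy-2-methylbut-2-enoate | CC(=O)OC/C=C(/C)C(=O)OC(C)(C)C | intermediate
15 | (2Z)-4-acetoxy-2-methylbut-2-enoic acid | CC(=O)OC/C=C(/C)C(=O)O | intermediate
16 | (2Z)-4-acetoxy-2-methylbut-2-enoic 2,4,6-trichlorobenzoic anhydride (mixed anhydride) | CC(=O)OC/C=C(/C)C(=O)OC(=O)c1c(Cl)cc(Cl)cc1Cl | intermediate
17 | (1S)-1-[4-hydroxy-3-(3-methylbut-2-enoyl)phenyl]ethyl (2Z)-4-acetoxy-2-methylbut-2-enoate | CC(=O)OC/C=C(/C)C(=O)O[C@@H](C)c1ccc(O)c(C(=O)C=C(C)C)c1 | target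

**Step count**
Total: 8 steps. Longest linear sequence: 5 steps (steps 1, 2, 3, 4, 8). The acid branch is 3 steps (5, 6, 7).

**Three steps most likely to fail**

Step 2. The carbene may bind palladium, the acidic β,γ-enone may be allylated a second time, and benzoin formation may compete. The fallback sets out from 3 and comes back at 5, which DBU converts to 6 as before. Both carbonyl groups of 3 are converted with propane-1,3-dithiol and BF3·OEt2 into 2-[2-methoxy-5-(2-methyl-1,3-dithian-2-yl)phenyl]-1,3-dithiane F1. Only the formyl-derived dithiane has a C2–H, so n-BuLi (THF, −30 °C) gives a single 2-lithiodithiane, a stoichiometric acyl anion of the Corey–Seebach type. Alkylation with 3-bromo-2-methylpropene gives 2-[2-methoxy-5-(2-methyl-1,3-dithian-2-yl)phenyl]-2-(2-methylallyl)-1,3-dithiane F2. MeI/CaCO3 in aqueous MeCN removes both dithianes and returns 5.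

Step 4. The chelating phenol may slow or poison the Ru catalyst, and the enone may be reduced at C=C or C=O. The fallback sets out from 8 and comes back at 9. It replaces the metal-hydride transfer by a biocatalytic reduction with an (S)-selective (Prelog) ketoreductase, NADP+ and isopropanol recycling, pH 7 buffer with DMSO cosolvent, 30 °C. The enzyme pocket accepts the small methyl ketone and rejects the bulky chelated enone. No new compound arises (F0).

Step 8. DMAP may isomerize the Z-enoate to the E isomer, the phenol may be acylated, and the phenoxide of the product may expel the carboxylate (quinone methide). The fallback sets out from 8 and comes back at 17. Step 4 is run with the (R,R)-TsDPEN catalyst to give 1-{2-hydroxy-5-[(1R)-1-hydroxyethyl]phenyl}-3-methylbut-2-en-1-one F3. A Mitsunobu reaction with acid 15 (PPh3, DIAD, toluene, −20 °C) then forms the ester with inversion. The carboxylate acts as nucleophile, so the acid is never activated and cannot isomerize, and the weakly acidic chelated phenol does not compete. The cost is a risk of partial racemization at the electron-rich benzylic centre.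

**Further compounds**
F1 | step 2 | 2-[2-methoxy-5-(2-methyl-1,3-dithian-2-yl)phenyl]-1,3-dithiane | COc1ccc(C2(C)SCCCS2)cc1C1SCCCS1
F2 | step 2 | 2-[2-methoxy-5-(2-methyl-1,3-dithian-2-yl)phenyl]-2-(2-methylallyl)-1,3-dithiane | COc1ccc(C2(C)SCCCS2)cc1C1(CC(C)=C)SCCCS1
F0 | step 4 | none | none
F3 | step 8 | 1-{2-hydroxy-5-[(1R)-1-hydroxyethyl]phenyl}-3-methylbut-2-en-1-one | C[C@@H](O)c1ccc(O)c(C(=O)C=C(C)C)c1
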